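The time asked, 12 h, lies 4.00 h beyond Tuesday's last reading, so a curve has to be carried past its end, and each given number must first be tested for what it moves.

all flasks: E 46 mM (held)
- Tuesday's: Z 0.047 M; run made earlier
- Sunday's: Z 0.30 M; run made earlier
- spring: Z 0.040 M; time 12 h
- noon: Z 0.060 M; time 12 h
- winter: Z 0.080 M; time 12 h
- autumn: Z 0.12 M; time 12 h
- dawn: Z 0.20 M; time 12 h

| run | time / h | D / % | Z / % |
|---|---|---|---|
| Tuesday's | 0.667 | 0.5 | 98.3 |
| Tuesday's | 1.50 | 0.9 | 96.1 |
| Tuesday's | 4.00 | 3.0 | 90.7 |
| Tuesday's | 8.00 | 4.6 | 81.7 |
| Sunday's | 2.00 | 0.1 | 99.4 |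
| Sunday's | 4.00 | 0.2 | 98.8 |
| Sunday's | 6.00 | 0.9 | 97.4 |
| Sunday's | 8.00 | 0.6 | 97.2 |

(readings scatter by 0.3 percentage points)

- solid, in amounts per volume of the solution: Z
- at the start none of X is dissolved
- what may be going on: L + X <-> D; L + X -> G; E <-> X; Z <-> L
- at the start none of Z is in solution
- "hardly changes" means that all values lie within two and a half points (for a concentration: within two and a half percent of the largest)

- [D] at the end for spring, noon, winter, autumn, dawn, in this order
- how that number moves from the first to the last of them (hardly changes / rises all the way / rises, then falls / falls, then rises / falls all the way)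

The charge of Z comes first. Sunday's run holds 6.38 times Tuesday's charge, yet at 8.00 h D amounts to 2.16 mM on Tuesday and 1.80 mM on Sunday, so D is close to zero order in the charge, and its fraction of the charge shrinks as the charge grows. At Tuesday's pace, spring, whose charge is the smallest, loses 32.3% of its Z by the end, so Z remains there. E needs no correction, being held at 46 mM, the same as on Tuesday and Sunday.

Next come the readings. Sunday's D reads 0.6% with a scatter of 0.3 percentage points, which is too coarse to build on, while Tuesday's reads 4.6% with the same scatter, so Tuesday's run must carry the number.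

Tuesday's readings suggest a bending curve. Tuesday's mean rate over 8.00 h is 0.270 mM/h, but its last stretch reads 0.188 mM/h, which is slower. The whole mean would give 3.24 mM at the end, so the later rate is used for the remaining hours. This reckoning gives the end amount of D 2.91 mM, the same for these charges, which is 7.28% of spring's charge.

The forecast gives 0.003 M for spring and 0.003 M for dawn, shape "hardly changes", holding that “all five should show the same”. The reckoning here agrees at that one digit.

The flasks give 0.00279 M in spring and 0.00279 M in dawn, and the row hardly changes.

L + X ⇌ D (K = 12.0 /M, k = 0.0120 /M/s); L + X → G (k = 7.40 × 10⁻⁴ /M/s); E ⇌ X, rate k3*(csat - [X]) (kL = 7.10 × 10⁻⁴ /s); Z ⇌ L, rate k4*(cs4 - [L]) while solid is left; crystals form when [L] > cs4 (solubility = 32.0 mM, k = 1.00 × 10⁻⁵ /s) Spring still holds 68.8% of its charge as Z at 12.0 h. Its D stands at 6.97% of the charge, against the 7.28% reckoned. The same 2.91 mM on dawn's charge makes 1.46%, and dawn holds D at 1.40% of its charge at 12.0 h.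

The earlier runs and the new flask come from a simulation with made-up constants, noise included.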